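What the flask would hold at 15 h was the question, and I reckoned it through the fraction of E left, which is the charge less what has gone to X and Z.

the same everywhere: Q 78 mM (held)
- theta: E 0.26 M; run made earlier
- gamma: E 1 M; run made earlier
- flask: E 0.52 M; time 15 h

- theta (time / h: X / %, Z / %): 2.00: 1.2, 1.7; 5.00: 4.3, 3.1; 10.0: 12.7, 5.1; 15.0: 21.4, 10.2
- gamma (time / h: X / %, Z / %): 1.33: 0, 1.1; 3.00: 2.6, 2.4; 6.00: 4.4, 3.6; 15.0: 8.7, 10.7

(scatter of a reading: 0.5 percentage points)

1. how much X the flask holds at 15 h, in percent of the E charged
2. how much Z the flask holds at 15 h, in percent of the E charged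
3. how much E the flask holds at 15 h, in percent of the E charged
4. concentration of D at 15 h, in M

- at the start none of D is dissolved
- on the list of suspects stand: Q <-> D; E + D -> X; E -> Z

At 15.0 h, Z read 10.2% in theta and 10.7% in gamma, a difference of 0.5 percentage points against a scatter of 0.5 points, so I gave the flask their mean, 10.4%. In concentration, cX read 55.6 mM in theta and 87.0 mM in gamma, a ratio of 1.56, less than the ratio of 3.85 between the two charges, so I took the crossing from Q to D for the rate-limiting step. Taking cX to rise with the charge, theta gave the flask a floor for X and gamma a roof, which put E left between 72.6% and 79.1%. To tighten this I drew cX as a straight line against the reciprocal of the charge, and the end-value of that line at endless E I called the gas ceiling, 98.0 mM. The line gave the flask cX 76.8 mM, so E left came to 74.8%.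

The forecast, “which points to limitation by gas transfer”, gave X 14.3%, Z 9.9%, E 75.8% and cD 0.013 M; its E stood inside my bracket, 1 point above my figure.

The flask gave X 14.6%, Z 9.55%, E 75.8% and cD 0.0169 M, which is 1.30 times the forecast's cD, and its E lay inside the bracket.

    Q ⇌ D, rate k1*(csat - [D]) (kL = 0.00160 min⁻¹)
    E + D → X (k = 0.0140 M⁻¹ min⁻¹)
    E → Z (k = 1.20 × 10⁻⁴ min⁻¹)

On a neighbouring flask, charged with 0.88 M of E and read at the same time, I used the gas ceiling of 98.0 mM again: the line gave cX 85.5 mM, which is 9.72% of that charge, and with the Z share of 10.4%, E left came to 79.8%, inside a bracket from 79.4% to 83.5%. That neighbouring flask held X 10.1%, Z 9.75% and E 80.2%, with cD at 0.0107 M, lower than the 0.0169 M of the first flask.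

The earlier runs and the new flask come from a simulation for substances that don't exist, noise included.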